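Remark on the chemistry: ring A is numbered C1–C6 from the butanoyl-bearing carbon and each ring B C1'–C6' from the bridge carbon (C3' butanoyl, C5' methyl, C6' methoxy). The key-step structures balance (two C20H22O4 plus one C13H14O2 give C53H58O10) and need no correction. Three points are chosen for safety:
- The benzylic bromide is reached through the aldehyde and the alcohol, not by direct bromomethylation.
- The metalated alkynyl ether is generated only once and stored as its tributylstannyl derivative. Both alkynes are then made from this one donor by palladium-catalysed coupling under neutral conditions, with butanoyl chloride as the acyl source.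
- A cation scavenger is present in the final ether cleavage.

## Structural features

The target, C36H44O12, is a trimeric acylphloroglucinol. A central benzene ring A (C1 butanoyl; C2, C4, C6 hydroxyl; C3, C5 methylene) is joined through two CH2 bridges to two identical outer rings B (C1' on the bridge, C2' OH, C3' butanoyl, C4' OH, C5' CH3, C6' OCH3). All eighteen aromatic carbons are substituted, there is no stereocentre and no double-bond geometry, and a mirror plane through C1 and C4 of ring A makes the two halves equivalent, so two-directional operations are natural. Each ketone lies between two phenolic hydroxyls and is held in hydrogen-bonded chelates, which govern the acidity of the phenols and the lability of any ether placed on those oxygens. The fragile elements are the diarylmethane bridges between very electron-rich rings, which strong acid can cleave or scramble by ipso protonation and loss of a stabilised benzylic cation, and the free polyphenol, which is sensitive to base and air. The real difficulty is twofold: the regiocontrolled hexasubstitution of ring A, and the single methyl ether at C6' of each ring B, which must be told apart from seven free hydroxyls. The key step uses the strict alternation of carbon-bearing (C1, C3, C5) and oxygen-bearing (C2, C4, C6) atoms around ring A: cut into the pairs C1–C2, C3–C4 and C5–C6, the ring is the head-to-tail trimer of three 1-alkoxyalkynes, one acylated and two arylmethylated.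

## Logic of the disconnections

15 to 14. Seven O–C bonds are cut: the three O–CH2Ph bonds at C2, C4 and C6 of ring A and the four O–CH3 bonds at C2' and C4'. All seven are either benzyl ethers or methyl ethers ortho to a ketone, so one boron halide can remove them together while the phenols stay masked through the whole build-up. The forward step must leave the two C6' methyl ethers in place and must not ionise the CH2 bridges.

14 to 13. The two C3'–C(=O) bonds are cut. C3' is the only unsubstituted carbon of each ring B and is activated by three methoxy groups, so the outer rings simplify to symmetric, ketone-free aryl units. The forward acylation must be mild enough to spare three benzyl ethers and both bridges.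

13 to two molecules of 12 and one of 7. The ring bonds C2–C3, C4–C5 and C6–C1 are cut. This is the largest simplification: a hexasubstituted arene becomes three acyclic alkynes, two of them identical, and the ketone and all three oxygens of ring A are already in place. The forward step must pair two donors with one acceptor, orient them head to tail, and run at or below room temperature.

12 to 5 and 11; 7 to 5 and 6. In 12 the CH2–C(sp) bond is cut, in 7 the C(=O)–C(sp) bond. Both alkynes then come from the same alkynyl donor 5, which makes the route convergent. The demand is that 5 transfers its alkynyl group near room temperature and without base or amine, once to a very ionisable benzylic halide and once to an acid chloride whose product is a strong Michael acceptor.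

5 to 3 through 4, and 3 to 1 and 2. The C(sp)–Sn bond is cut, which leads through the metalated alkyne 4 back to 3. In 3 the C(sp2)–O bond is cut, so the oxygen substituent comes from 1 and both alkyne carbons from 2. Parking the reactive anion on tin means that 4 is made in one flask only and that 5 can be freed of salts and kept cold. The forward elimination must be run cold with just over two equivalents of base, and 5 must not be heated.

11 to 10, 9 and 8. The C–Br bond, then the carbinol C–H bond, then the C1'–CHO bond are cut. The formyl group deactivates the ring after one substitution, so only one of the two equivalent positions of 8 reacts; direct halomethylation offers no such control. The price is two extra steps, and 11 has to be used as soon as it is made.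

## Other disconnections considered

Alternative 1: The cut runs through both outer rings, at bonds C1'–C2' and C5'–C6' of each ring B. Ring A then survives as the bis(ynol ether) 1,3,5-tris(benzyloxy)-2,4-bis(3-methoxyprop-2-yn-1-yl)benzene A1, and the four-carbon partner is 3-ethoxy-2-methylcyclobut-2-en-1-one A2. Heating A1 with two equivalents of A2 would start a Danheiser benzannulation on each arm (ring opening of the cyclobutenone, ketene–alkyne [2+2] cycloaddition, second ring opening, six-electron electrocyclisation, tautomerisation) and give 1,3,5-tris(benzyloxy)-2,4-bis[(4-ethoxy-2-hydroxy-6-methoxy-5-methylphenyl)methyl]benzene A3.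
- In its favour: the reaction is thermal and two-component, and its regiochemistry is well precedented for alkoxyalkynes. The methyl ynol ether arms of A1 cannot undergo the benzyl shift that threatens 5, 7 and 12. Ring B of A3 emerges with three different oxygens (OH at C2', OEt at C4', OMe at C6'), so the lone methyl ether is placed by construction and only one chelated ether per ring would have to be cleaved later. On this point Alternative 1 is better than the chosen plan.
- Against it: A3 carries none of the three butanoyl groups. Three Friedel–Crafts acylations would follow, one at C1 of ring A between two benzyloxy groups, and the free C2' phenols of A3 would compete as oxygen nucleophiles. The doubly activated propargylic CH2 groups of A1 may isomerise at the temperatures a cyclobutenone opening needs, and A1 and A2 must themselves be prepared.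
- Comparison: structurally, the chosen step closes the ring that is hardest to substitute and delivers its ketone, whereas Alternative 1 closes the two rings that are available as simple aromatics. Mechanistically, the pericyclic cascade leading to A3 has closer precedent than the proposed metal-catalysed trimerisation, which is an advantage. In step economy the alternative is estimated to be two to three steps longer.

Alternative 2: No skeletal bond is cut. The two C6'–O–CH3 bonds are disconnected, which leads back to the hexaphenol 1-{2,4,6-tris(benzyloxy)-3,5-bis[(3-butanoyl-2,4,6-trihydroxy-5-methylphenyl)methyl]phenyl}butan-1-one A4. K2CO3 and one equivalent of dimethyl sulfate per outer ring would methylate the C6' hydroxyl of A4, the only one on each ring B that is not hydrogen-bonded to the C3' ketone. The product would be the bis(methyl ether) 1-{2,4,6-tris(benzyloxy)-3,5-bis[(3-butanoyl-2,4-dihydroxy-6-methoxy-5-methylphenyl)methyl]phenyl}butan-1-one A5, and hydrogenolysis of the three benzyl ethers of A5 would finish.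
- In its favour: acylphloroglucinols are generally O-alkylated para to the acyl group first. The oxygen pattern of A5 is decided by adding a group, not by discriminating between like ethers, and the closing hydrogenolysis of A5 is gentler than a boron halide. On the oxygen question Alternative 2 is the equal of, or better than, the chosen plan.
- Against it: the step settles only the last oxygen and leaves the assembly of the carbon framework of A4 open. A4 contains two fully substituted triphenolic rings that may be oxidised, C-methylated with dearomatisation, or methylated twice on one ring while the other stays untouched, so A5 may arrive mixed with its isomers.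
- Comparison: structurally the step from A4 to A5 forms no ring and no C–C bond, against one ring and three bonds. Mechanistically it is acidity-controlled where the chosen endgame is chelation-controlled, and the two selectivity bets are of similar size. Step economy cannot be judged in full because the route to A4 is undefined; the endgame alone is one step longer.

Alternative 3: Both CH2–C1' bonds are cut. This gives a central bis-electrophile, 1-[2,4,6-tris(benzyloxy)-3,5-bis(chloromethyl)phenyl]butan-1-one A6, and two equivalents of 1-(3-bromo-2,4,6-trimethoxy-5-methylphenyl)butan-1-one A8. Zinc insertion (Zn, LiCl) into both C–Cl bonds of A6 would give the bis(benzylzinc chloride) {[2,4,6-tris(benzyloxy)-5-butanoyl-1,3-phenylene]bis(methylene)}bis(chloridozinc) A7. A twofold Negishi coupling of A7 with A8 under Pd(OAc)2 and SPhos would then give 1-{2,4,6-tris(benzyloxy)-3,5-bis[(3-butanoyl-2,4,6-trimethoxy-5-methylphenyl)methyl]phenyl}butan-1-one A9, which is the same compound as 14.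
- In its favour: benzylzinc–aryl bromide coupling is a precedented bond-forming type, and the LiCl-promoted zinc insertion into A6 tolerates ketones. All three butanoyl groups are in place before the coupling, so no acylation is needed on a benzyl-ether-laden intermediate, and the regiochemistry is fixed by the halogen positions of A6 and A8. On precedent and on step count (about six steps, longest line four) Alternative 3 is better than the chosen plan.
- Against it: both partners are di-ortho-substituted (the benzylic zinc of A7 between two benzyloxy groups, the bromide of A8 between two methoxy groups), so oxidative addition and transmetalation should be slow. A bis-organozinc such as A7, itself made from a bis-benzylic chloride, invites protodezincation and Wurtz-type oligomerisation. Making A6 requires acidic chloromethylation of a benzyl-protected acylphloroglucinol.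
- Comparison: structurally it joins three preformed aromatic rings and takes ring A from a purchased phloroglucinol, whereas the chosen plan builds ring A and sets all six of its substituents in one operation. Because A9 equals 14, the two plans share the final deprotection and its selectivity question, so they are equal there.

Key step: step 8

## Route

Step 1
Reactants: 1 benzyl alcohol; 2 trichloroethylene
Product: 3 ({[(E)-1,2-dichloroethenyl]oxy}methyl)benzene (benzyl (E)-1,2-dichlorovinyl ether)
Conditions: KH (1.1 equiv), THF, 0 °C; then 2, −50 °C → rt
Reagents that add atoms: none
Why: The alkoxide of 1 replaces one vinylic chloride of 2 by the known base-mediated elimination–addition sequence used for alkyl 1,2-dichlorovinyl ethers; anti addition fixes the E geometry, which is lost again in the next step.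

Step 2
Reactants: 3 ({[(E)-1,2-dichloroethenyl]oxy}methyl)benzene
Product: 5 tributyl[(benzyloxy)ethynyl]stannane, via lithium (benzyloxy)ethynide 4 (not isolated)
Conditions: n-BuLi (2.05 equiv), THF, −78 → −40 °C; then Bu3SnCl (1.0 equiv), −78 → 0 °C; pentane, cold aq. NaHCO3; basic alumina; not distilled, stored at −20 °C
Reagents that add atoms: tributyltin chloride CCCC[Sn](Cl)(CCCC)CCCC
Why: Two equivalents of n-BuLi convert the dichlorovinyl ether into the lithium alkoxyacetylide (deprotonation, chloride loss, chlorine–lithium exchange), and stannylation of a lithium acetylide with Bu3SnCl is standard; the ethoxy analogue of 5 is a known, storable Stille reagent. The acetylide is thus made in one flask only and becomes a neutral alkynyl donor for both later couplings.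

Step 3
Reactants: 5 tributyl[(benzyloxy)ethynyl]stannane; 6 butanoyl chloride
Product: 7 1-(benzyloxy)hex-1-yn-3-one
Conditions: PdCl2(PPh3)2 (3 mol %), ClCH2CH2Cl, 20 → 35 °C; cold Et3N-deactivated silica
Reagents that add atoms: none
Why: Stille ketone synthesis: the acid chloride adds oxidatively to zerovalent palladium, the alkynyl group is transferred from tin and reductive elimination gives the ynone; coupling of alkynylstannanes with acid chlorides is known chemistry. No amine or strong base is present to add to the push–pull ynone, and the temperature stays well below that at which benzyl ynol ethers rearrange.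

Step 4
Reactants: 8 2,4,6-trimethoxytoluene
Product: 9 2,4,6-trimethoxy-3-methylbenzaldehyde
Conditions: POCl3, DMF, 0 °C → rt; then aq. NaOAc
Reagents that add atoms: N,N-dimethylformamide CN(C)C=O; water O
Why: Vilsmeier–Haack formylation of a trimethoxyarene; the two free ring positions of 8 are equivalent and the formyl group deactivates the ring, so substitution should stop at one carbon.

Step 5
Reactants: 9 2,4,6-trimethoxy-3-methylbenzaldehyde
Product: 10 (2,4,6-trimethoxy-3-methylphenyl)methanol
Conditions: NaBH4, MeOH–THF, 0 °C
Reagents that add atoms: none
Why: Borohydride reduction of an aryl aldehyde; the basic medium avoids acid, which would ionise this very electron-rich benzylic alcohol.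

Step 6
Reactants: 10 (2,4,6-trimethoxy-3-methylphenyl)methanol
Product: 11 2-(bromomethyl)-1,3,5-trimethoxy-4-methylbenzene
Conditions: PBr3 (0.4 equiv), Et2O, −10 °C, 20 min; cold aq. NaHCO3 wash; dried solution used at once
Reagents that add atoms: phosphorus tribromide BrP(Br)Br
Why: Standard conversion of a benzylic alcohol into the bromide with PBr3; 2,4,6-trialkoxybenzyl halides ionise readily, so the bromide is kept cold, freed of acid and not stored.

Step 7
Reactants: 5 tributyl[(benzyloxy)ethynyl]stannane; 11 2-(bromomethyl)-1,3,5-trimethoxy-4-methylbenzene
Product: 12 2-[3-(benzyloxy)prop-2-yn-1-yl]-1,3,5-trimethoxy-4-methylbenzene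
Conditions: Pd2(dba)3 (2.5 mol %), P(2-furyl)3 (10 mol %), THF, 20 °C, fresh solution of 11; work-up below 20 °C, Et3N-deactivated silica
Reagents that add atoms: none
Why: Stille coupling of a benzylic bromide with an alkynylstannane: SN2-type oxidative addition to zerovalent palladium, alkynyl transfer from tin and reductive elimination form the CH2–C(sp) bond. The medium is neutral and non-basic, which protects the very ionisable bromide from self-condensation and the benzyl ynol ether from rearrangement.

Step 8
Reactants: 12 2-[3-(benzyloxy)prop-2-yn-1-yl]-1,3,5-trimethoxy-4-methylbenzene (2.2 equiv); 7 1-(benzyloxy)hex-1-yn-3-one (1.0 equiv)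
Product: 13 1-{2,4,6-tris(benzyloxy)-3,5-bis[(2,4,6-trimethoxy-3-methylphenyl)methyl]phenyl}butan-1-one
Conditions: [Rh(cod)2]BF4 (10 mol %), rac-BINAP (10 mol %), H2 (1 atm, 30 min) then Ar, CH2Cl2, 20 °C; 12 added over 4 h to 7 and catalyst
Reagents that add atoms: none
Why: Proposed new method: the cationic monovalent rhodium bisphosphine fragment should bind one molecule of 12 and the ynone 7 and couple them oxidatively, the nucleophilic CH2Ar-bearing carbon of 12 (future C3) bonding to the electrophilic oxygen-bearing carbon of 7 (future C2), to give a rhodacyclopentadiene of trivalent rhodium with the metal on C1 and C4; a second molecule of 12 then inserts so that its CH2Ar-bearing carbon (C5) bonds to the alkoxy-substituted C4, and reductive elimination joins C6 to C1 and returns the catalyst. The closest known reaction types are the cross-cyclotrimerisation of two electron-rich alkynes with one electron-poor alkyne and the room-temperature cyclotrimerisation of aryl ethynyl ethers, both under cationic monovalent rhodium catalysts with BINAP-type ligands; a donor alkyl ynol ether paired with a push–pull alkoxy ynone has not been shown. Ring A closes on the metal template (oxidative cyclisation, insertion, reductive elimination), so the three ring bonds C2–C3, C4–C5 and C6–C1 form without a separate cyclisation event. No stereocentre is created. Two selectivities are needed: the two-to-one pairing, which should follow because the electron-poor ynone is the best partner for the first coupling while the resulting electron-poor metallacycle prefers an electron-rich third alkyne, helped by slow addition of 12; and the head-to-tail orientation, which should follow because every new bond then joins a nucleophilic alkyne carbon to an alkoxy-bearing electrophilic one. The run is held at 20 °C because benzyl ynol ethers rearrange to ketenes on warming.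

Step 9
Reactants: 13 1-{2,4,6-tris(benzyloxy)-3,5-bis[(2,4,6-trimethoxy-3-methylphenyl)methyl]phenyl}butan-1-one
Product: 14 1-{2,4,6-tris(benzyloxy)-3,5-bis[(3-butanoyl-2,4,6-trimethoxy-5-methylphenyl)methyl]phenyl}butan-1-one
Conditions: n-PrCO2H (3 equiv), (CF3CO)2O (3 equiv), CH2Cl2, 0 °C → rt
Reagents that add atoms: butanoic acid CCCC(=O)O
Why: Friedel–Crafts acylation by the mixed butanoic trifluoroacetic anhydride; C3' is the only unsubstituted carbon of each ring B and is activated by two ortho and one para methoxy group. Metal-free conditions are chosen so that no chelating Lewis acid strips the benzyl ethers next to the ring A ketone.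

Step 10
Reactants: 14 1-{2,4,6-tris(benzyloxy)-3,5-bis[(3-butanoyl-2,4,6-trimethoxy-5-methylphenyl)methyl]phenyl}butan-1-one
Product: 15 1-{3,5-bis[(3-butanoyl-2,4-dihydroxy-6-methoxy-5-methylphenyl)methyl]-2,4,6-trihydroxyphenyl}butan-1-one
Conditions: BCl3 (12 equiv), C6HMe5 (9 equiv), CH2Cl2, −78 °C → rt; MeOH, then aq. NaHCO3
Reagents that add atoms: none
Why: BCl3 cleaves aryl benzyl ethers at low temperature, the benzyl cation being trapped by pentamethylbenzene, and on warming should remove the methyl groups at C2' and C4' through six-membered boron chelates with the C3' ketone (chelation-controlled ortho demethylation). The C6' methyl ether is para to the ketone, cannot chelate and has no neighbouring oxygen, so it should be retained.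

## Compound list

1 | benzyl alcohol | OCc1ccccc1 | starting material
2 | trichloroethylene | ClC=C(Cl)Cl | starting material
3 | ({[(E)-1,2-dichloroethenyl]oxy}methyl)benzene | Cl/C=C(/Cl)OCc1ccccc1 | intermediate
4 | lithium (benzyloxy)ethynide | [Li]C#COCc1ccccc1 | intermediate (not isolated)
5 | tributyl[(benzyloxy)ethynyl]stannane | CCCC[Sn](CCCC)(CCCC)C#COCc1ccccc1 | intermediate
6 | butanoyl chloride | CCCC(Cl)=O | starting material
7 | 1-(benzyloxy)hex-1-yn-3-one | CCCC(=O)C#COCc1ccccc1 | intermediate
8 | 2,4,6-trimethoxytoluene | Cc1c(OC)cc(OC)cc1OC | starting material
9 | 2,4,6-trimethoxy-3-methylbenzaldehyde | COc1cc(OC)c(C=O)c(OC)c1C | intermediate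
10 | (2,4,6-trimethoxy-3-methylphenyl)methanol | COc1cc(OC)c(CO)c(OC)c1C | intermediate
11 | 2-(bromomethyl)-1,3,5-trimethoxy-4-methylbenzene | COc1cc(OC)c(CBr)c(OC)c1C | intermediate
12 | 2-[3-(benzyloxy)prop-2-yn-1-yl]-1,3,5-trimethoxy-4-methylbenzene | COc1cc(OC)c(CC#COCc2ccccc2)c(OC)c1C | intermediate
13 | 1-{2,4,6-tris(benzyloxy)-3,5-bis[(2,4,6-trimethoxy-3-methylphenyl)methyl]phenyl}butan-1-one | CCCC(=O)c1c(OCc2ccccc2)c(Cc2c(OC)cc(OC)c(C)c2OC)c(OCc2ccccc2)c(Cc2c(OC)cc(OC)c(C)c2OC)c1OCc1ccccc1 | intermediate
14 | 1-{2,4,6-tris(benzyloxy)-3,5-bis[(3-butanoyl-2,4,6-trimethoxy-5-methylphenyl)methyl]phenyl}butan-1-one | CCCC(=O)c1c(OCc2ccccc2)c(Cc2c(OC)c(C(=O)CCC)c(OC)c(C)c2OC)c(OCc2ccccc2)c(Cc2c(OC)c(C(=O)CCC)c(OC)c(C)c2OC)c1OCc1ccccc1 | intermediate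
15 | 1-{3,5-bis[(3-butanoyl-2,4-dihydroxy-6-methoxy-5-methylphenyl)methyl]-2,4,6-trihydroxyphenyl}butan-1-one | CCCC(=O)c1c(O)c(Cc2c(O)c(C(=O)CCC)c(O)c(C)c2OC)c(O)c(Cc2c(O)c(C(=O)CCC)c(O)c(C)c2OC)c1O | target

## Step count and least certain steps

Total step count: 10. Longest linear sequence: 7 steps (steps 4 to 10, from 8 to 15).

**Step 8 (key step).**
- Most likely to go wrong: homotrimerisation of 12, mis-paired or regioisomeric cross-trimers, sequestration of the cationic rhodium by the electron-rich arene rings, and metal-induced rearrangement of the benzyl ynol ethers. The three-component selectivity rests only on an electronic bias that is untested for these partners.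
- Fallback (known chemistry, sets out from 8 and returns at 13): ring A is taken from commercial 1-(2,4,6-trihydroxyphenyl)butan-1-one instead of being built. Double Mannich aminomethylation (CH2O, Me2NH, EtOH) should give 1-{3,5-bis[(dimethylamino)methyl]-2,4,6-trihydroxyphenyl}butan-1-one F1. Heating F1 with an excess of 8 in AcOH (loss of dimethylamine, then Friedel–Crafts-type conjugate addition of the arene at one of its two equivalent free positions) should give 1-{2,4,6-trihydroxy-3,5-bis[(2,4,6-trimethoxy-3-methylphenyl)methyl]phenyl}butan-1-one F2. Tri-O-benzylation of F2 (BnBr, Cs2CO3, DMF) then leads to 13.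

**Step 10.**
- Most likely to go wrong: incomplete cleavage of the second chelated methoxy group on each ring B once the ketone is tied up in its first boron chelate, or, under forcing, loss of the C6' methyl ether and acid-induced scission of the bridges. The step asks one reagent to discriminate between three hindered methyl ethers on the same ring.
- Fallback (sets out from 8 and returns at 15): the oxygen pattern is settled on a monomer and the trimer is assembled by methylene bridging. Acylation of 8 (n-PrCO2H, (CF3CO)2O) gives 1-(2,4,6-trimethoxy-3-methylphenyl)butan-1-one F3. Exhaustive demethylation of F3 with BBr3 gives 1-(2,4,6-trihydroxy-3-methylphenyl)butan-1-one F4. Para-selective O-methylation of F4 (Me2SO4, 1 equiv, K2CO3, acetone) gives 1-(2,6-dihydroxy-4-methoxy-3-methylphenyl)butan-1-one F5. Two equivalents of F5 are then heated in dioxane with the bis-Mannich base F1, prepared as in the fallback for step 8, and alkylation at the one free ring carbon of F5 should give 15.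

**Step 9.**
- Most likely to go wrong: acid-triggered cleavage of the CH2 bridges (ipso protonation and loss of a stabilised benzylic cation), loss of benzyl groups, or a stalled second acylation at the crowded C3' position.
- Fallback (sets out from 13 and returns at 14): the ketone is built in three milder operations. Vilsmeier–Haack formylation at both C3' positions (POCl3, DMF) gives 3,3'-{[2,4,6-tris(benzyloxy)-5-butanoyl-1,3-phenylene]bis(methylene)}bis(2,4,6-trimethoxy-5-methylbenzaldehyde) F6. Addition of n-PrMgBr to F6 (THF, −78 °C), which should favour the aldehydes over the hindered ring A ketone, gives 1-{2,4,6-tris(benzyloxy)-3,5-bis{[3-(1-hydroxybutyl)-2,4,6-trimethoxy-5-methylphenyl]methyl}phenyl}butan-1-one F7 as a mixture of stereoisomers. Oxidation of F7 with MnO2 in CH2Cl2 then leads to 14.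

**Step 7.**
- Most likely to go wrong: alkynyl transfer from tin that is slower than ionisation and self-condensation of the benzylic bromide, homocoupling of the benzylpalladium intermediate, or protodestannylation of 5 by traces of acid carried over with 11.
- Fallback (sets out from 3 and returns at 12): the bond is made by a polar substitution in place of the catalytic cycle. 3 is converted into the acetylide 4 exactly as in step 2 (n-BuLi, THF, −78 → −40 °C), and 4 is alkylated directly by 11 in THF–DMPU at −78 → −20 °C to give 12. This SN2 alkylation of a lithium alkoxyacetylide by a reactive halide is known chemistry and makes no new compound.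

**Step 3.**
- Most likely to go wrong: addition of hydrogen chloride, carried in with the acid chloride, across the ynol ether of 5 or the push–pull triple bond of 7, or hydration of 7 on the silica, because the oxygen-bearing alkyne carbon is strongly electrophilic.
- Fallback (sets out from 3 and returns at 7): the acetylide 4, generated from 3 as in step 2, is added to butanal at −78 °C to give racemic 1-(benzyloxy)hex-1-yn-3-ol F8. Neutral oxidation of F8 with MnO2 in CH2Cl2 gives 7 without any acid chloride or amine present.

## Further compounds

F1 | step 8 | 1-{3,5-bis[(dimethylamino)methyl]-2,4,6-trihydroxyphenyl}butan-1-one | CCCC(=O)c1c(O)c(CN(C)C)c(O)c(CN(C)C)c1O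
F2 | step 8 | 1-{2,4,6-trihydroxy-3,5-bis[(2,4,6-trimethoxy-3-methylphenyl)methyl]phenyl}butan-1-one | CCCC(=O)c1c(O)c(Cc2c(OC)cc(OC)c(C)c2OC)c(O)c(Cc2c(OC)cc(OC)c(C)c2OC)c1O
F3 | step 10 | 1-(2,4,6-trimethoxy-3-methylphenyl)butan-1-one | CCCC(=O)c1c(OC)cc(OC)c(C)c1OC
F4 | step 10 | 1-(2,4,6-trihydroxy-3-methylphenyl)butan-1-one | CCCC(=O)c1c(O)cc(O)c(C)c1O
F5 | step 10 | 1-(2,6-dihydroxy-4-methoxy-3-methylphenyl)butan-1-one | CCCC(=O)c1c(O)cc(OC)c(C)c1O
F6 | step 9 | 3,3'-{[2,4,6-tris(benzyloxy)-5-butanoyl-1,3-phenylene]bis(methylene)}bis(2,4,6-trimethoxy-5-methylbenzaldehyde) | CCCC(=O)c1c(OCc2ccccc2)c(Cc2c(OC)c(C=O)c(OC)c(C)c2OC)c(OCc2ccccc2)c(Cc2c(OC)c(C=O)c(OC)c(C)c2OC)c1OCc1ccccc1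
F7 | step 9 | 1-{2,4,6-tris(benzyloxy)-3,5-bis{[3-(1-hydroxybutyl)-2,4,6-trimethoxy-5-methylphenyl]methyl}phenyl}butan-1-one (mixture of stereoisomers) | CCCC(=O)c1c(OCc2ccccc2)c(Cc2c(OC)c(C(O)CCC)c(OC)c(C)c2OC)c(OCc2ccccc2)c(Cc2c(OC)c(C(O)CCC)c(OC)c(C)c2OC)c1OCc1ccccc1
F0 | step 7 | none | none
F8 | step 3 | 1-(benzyloxy)hex-1-yn-3-ol (racemic) | CCCC(O)C#COCc1ccccc1
A1 | alternative 1 | 1,3,5-tris(benzyloxy)-2,4-bis(3-methoxyprop-2-yn-1-yl)benzene | COC#CCc1c(OCc2ccccc2)cc(OCc2ccccc2)c(CC#COC)c1OCc1ccccc1
A2 | alternative 1 | 3-ethoxy-2-methylcyclobut-2-en-1-one | CCOC1=C(C)C(=O)C1
A3 | alternative 1 | 1,3,5-tris(benzyloxy)-2,4-bis[(4-ethoxy-2-hydroxy-6-methoxy-5-methylphenyl)methyl]benzene | CCOc1cc(O)c(Cc2c(OCc3ccccc3)cc(OCc3ccccc3)c(Cc3c(O)cc(OCC)c(C)c3OC)c2OCc2ccccc2)c(OC)c1C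
A4 | alternative 2 | 1-{2,4,6-tris(benzyloxy)-3,5-bis[(3-butanoyl-2,4,6-trihydroxy-5-methylphenyl)methyl]phenyl}butan-1-one | CCCC(=O)c1c(OCc2ccccc2)c(Cc2c(O)c(C(=O)CCC)c(O)c(C)c2O)c(OCc2ccccc2)c(Cc2c(O)c(C(=O)CCC)c(O)c(C)c2O)c1OCc1ccccc1
A5 | alternative 2 | 1-{2,4,6-tris(benzyloxy)-3,5-bis[(3-butanoyl-2,4-dihydroxy-6-methoxy-5-methylphenyl)methyl]phenyl}butan-1-one | CCCC(=O)c1c(OCc2ccccc2)c(Cc2c(O)c(C(=O)CCC)c(O)c(C)c2OC)c(OCc2ccccc2)c(Cc2c(O)c(C(=O)CCC)c(O)c(C)c2OC)c1OCc1ccccc1
A6 | alternative 3 | 1-[2,4,6-tris(benzyloxy)-3,5-bis(chloromethyl)phenyl]butan-1-one | CCCC(=O)c1c(OCc2ccccc2)c(CCl)c(OCc2ccccc2)c(CCl)c1OCc1ccccc1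
A7 | alternative 3 | {[2,4,6-tris(benzyloxy)-5-butanoyl-1,3-phenylene]bis(methylene)}bis(chloridozinc) | CCCC(=O)c1c(OCc2ccccc2)c(C[Zn]Cl)c(OCc2ccccc2)c(C[Zn]Cl)c1OCc1ccccc1
A8 | alternative 3 | 1-(3-bromo-2,4,6-trimethoxy-5-methylphenyl)butan-1-one | CCCC(=O)c1c(OC)c(Br)c(OC)c(C)c1OC
A9 | alternative 3 | 1-{2,4,6-tris(benzyloxy)-3,5-bis[(3-butanoyl-2,4,6-trimethoxy-5-methylphenyl)methyl]phenyl}butan-1-one | CCCC(=O)c1c(OCc2ccccc2)c(Cc2c(OC)c(C(=O)CCC)c(OC)c(C)c2OC)c(OCc2ccccc2)c(Cc2c(OC)c(C(=O)CCC)c(OC)c(C)c2OC)c1OCc1ccccc1
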